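**Retrosynthetic overview**
1. 26 ⇒ (Z)-enone 24. The C3–O bond is made by a face-selective cis-epoxidation, and the Cβ–O bond is then exchanged for C–Cl with inversion. This sets C2 and C3.
2. 24 ⇒ Weinreb amide 20 + (Z)-propenyllithium. 20 ⇒ sp3–sp2 Negishi cut at C9–C10 into zinc reagent 19 and vinyl iodide 12.
3. 19 ⇒ (R)-citronellic acid 13, so the C6 centre is bought. 12 ⇒ methyl alkyne 10, where syn-hydrozirconation fixes 10E.
4. 10 ⇒ C–O ring closure (5-exo-dig) of (Z)-enynol 9 ⇐ Sonogashira coupling of 6 and 8. 6 ⇐ anti-carbomagnesiation of propargyl alcohol.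
5. Ring order: the terminal furan is bought (7), the central furan is closed in step 4, and a transient oxirane is closed and opened in step 11. No protecting groups are used.

Assumption: the SMILES reads as (2S,3S,6R,10E), a syn chlorohydrin. The sense of induction of the BINOL-type ligands is assigned by analogy, and the antipodal ligand is equally available if a model run shows the opposite sense.

**Step 1**
Reactants: 1 pent-3-yn-1-ol
Product: 2 5-bromopent-2-yne
Conditions: CBr4, PPh3, CH2Cl2, 0 °C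
Reagents that add atoms: carbon tetrabromide, BrC(Br)(Br)Br
Why: Appel bromination displaces the alkoxyphosphonium group of the primary alcohol by SN2 and leaves the internal alkyne untouched.

**Step 2**
Reactants: 2 5-bromopent-2-yne (2.4 equiv); 3 prop-2-yn-1-ol
Product: 6 (Z)-2-(iodomethylidene)hept-5-yn-1-ol, via pent-3-yn-1-ylmagnesium bromide 4 (not isolated), via chelated alkenylmagnesium alkoxide 5 (not isolated)
Conditions: Mg, THF; 3, CuI (15 mol%), Et2O/THF, −10 °C → rt; I2, −30 °C; aq NH4Cl
Reagents that add atoms: iodine, II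
Why: Copper-catalysed anti-carbomagnesiation of the propargylic alkoxide puts the alkyl group on C2 and magnesium on C3 inside a five-membered chelate, so iodinolysis with retention gives only the Z iodide with I cis to CH2OH.

**Step 3**
Reactants: 7 furan-3-carbaldehyde
Product: 8 3-ethynylfuran
Conditions: dimethyl (1-diazo-2-oxopropyl)phosphonate, K2CO3, MeOH, rt
Reagents that add atoms: dimethyl (1-diazo-2-oxopropyl)phosphonate, CC(=O)C(=[N+]=[N-])P(=O)(OC)OC
Why: Ohira–Bestmann (Seyferth–Gilbert) homologation converts the non-enolisable aldehyde into the terminal alkyne under mild carbonate conditions that the furan tolerates.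

**Step 4**
Reactants: 6 (Z)-2-(iodomethylidene)hept-5-yn-1-ol; 8 3-ethynylfuran
Product: 10 2-(furan-3-ylmethyl)-4-(pent-3-yn-1-yl)furan, via (Z)-enynol 9 (not isolated)
Conditions: PdCl2(PPh3)2 (3 mol%), CuI (6 mol%), Et3N, DMF, rt; then 80 °C
Reagents that add atoms: none
Why: Sonogashira coupling keeps the Z geometry that holds CH2OH next to the alkyne, so Pd/Cu-promoted 5-exo-dig hydroalkoxylation forms the ring C–O bond and tautomerisation of the 2-alkylidene-2,5-dihydrofuran gives the 2,4-disubstituted furan (enynol cycloisomerisation).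

**Step 5**
Reactants: 10 2-(furan-3-ylmethyl)-4-(pent-3-yn-1-yl)furan
Product: 12 2-(furan-3-ylmethyl)-4-[(3E)-4-iodopent-3-en-1-yl]furan, via alkenylzirconocene chloride 11 (not isolated)
Conditions: Cp2Zr(H)Cl (2 equiv), THF, 45 °C; I2, −78 °C
Reagents that add atoms: iodine, II
Why: Syn-hydrozirconation under equilibrating conditions places Zr on the methyl-bearing alkyne carbon, and iodinolysis with retention fixes the E geometry of the later trisubstituted alkene.

**Step 6**
Reactants: 13 (3R)-3,7-dimethyloct-6-enoic acid ((R)-citronellic acid)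
Product: 15 (3R)-N-methoxy-N,3,7-trimethyloct-6-enamide, via acyl imidazolide 14 (not isolated)
Conditions: CDI, CH2Cl2, rt; MeNH(OMe)·HCl
Reagents that add atoms: N,O-dimethylhydroxylamine hydrochloride, CNOC.Cl
Why: CDI activation and aminolysis (Weinreb amide formation) do not touch C3, so the R centre of the chiral-pool acid is carried over unchanged.

**Step 7**
Reactants: 15 (3R)-N-methoxy-N,3,7-trimethyloct-6-enamide
Product: 17 (3R)-6-hydroxy-N-methoxy-N,3-dimethylhexanamide, via aldehyde 16 (not isolated)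
Conditions: O3, CH2Cl2/MeOH, −78 °C; NaBH4, −78 → 0 °C
Reagents that add atoms: ozone, [O-][O+]=O
Why: Ozonolysis cleaves the only alkene, and the reductive borohydride work-up stops at the primary alcohol because the Weinreb amide is inert to NaBH4 at 0 °C.

**Step 8**
Reactants: 17 (3R)-6-hydroxy-N-methoxy-N,3-dimethylhexanamide
Product: 18 (3R)-6-iodo-N-methoxy-N,3-dimethylhexanamide
Conditions: I2, PPh3, imidazole, CH2Cl2, 0 °C
Reagents that add atoms: iodine, II
Why: Appel-type iodination converts the primary alcohol by SN2 far from the stereocentre.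

**Step 9**
Reactants: 18 (3R)-6-iodo-N-methoxy-N,3-dimethylhexanamide; 12 2-(furan-3-ylmethyl)-4-[(3E)-4-iodopent-3-en-1-yl]furan
Product: 20 (3R,7E)-10-[5-(furan-3-ylmethyl)furan-3-yl]-N-methoxy-N,3,7-trimethyldec-7-enamide, via alkylzinc iodide 19 (not isolated)
Conditions: Zn dust, LiCl, THF, 40 °C; 12, PdCl2(dppf) (4 mol%), rt → 40 °C
Reagents that add atoms: none
Why: LiCl-assisted zinc insertion tolerates the Weinreb amide, and the Negishi sp3–sp2 coupling with the wide-bite-angle dppf ligand proceeds with retention of the E geometry and little β-hydride elimination.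

**Step 10**
Reactants: 20 (3R,7E)-10-[5-(furan-3-ylmethyl)furan-3-yl]-N-methoxy-N,3,7-trimethyldec-7-enamide; 21 (Z)-1-bromoprop-1-ene
Product: 24 (2Z,6R,10E)-13-[5-(furan-3-ylmethyl)furan-3-yl]-6,10-dimethyltrideca-2,10-dien-4-one, via (Z)-prop-1-enyllithium 22 (not isolated), via lithium hemiaminal alkoxide 23 (not isolated)
Conditions: 21, t-BuLi (2 equiv per 21), Et2O/THF, −78 °C; 20, −78 °C; AcOH/THF, −78 °C
Reagents that add atoms: none
Why: Br/Li exchange at −78 °C retains the Z geometry, the chelated tetrahedral adduct of the Weinreb ketone synthesis prevents over-addition, and the cold acidic quench releases the (Z)-enone without amine-induced isomerisation.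

**Step 11**
Reactants: 24 (2Z,6R,10E)-13-[5-(furan-3-ylmethyl)furan-3-yl]-6,10-dimethyltrideca-2,10-dien-4-one
Product: 26 (2S,3S,6R,10E)-2-chloro-13-[5-(furan-3-ylmethyl)furan-3-yl]-3-hydroxy-6,10-dimethyltridec-10-en-4-one, via cis-epoxy ketone 25 (not isolated)
Conditions: Yb(Oi-Pr)3 (10 mol%), (S)-3-(hydroxymethyl)-BINOL (14 mol%), t-BuOOH (1.3 equiv, decane), 4 Å MS, THF, rt; then pyridine·HCl (1.5 equiv), −20 → 0 °C
Reagents that add atoms: tert-butyl hydroperoxide, CC(C)(C)OO; pyridine hydrochloride, c1cc[nH+]cc1.[Cl-]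
Why: Proposed new method: a one-flask catalytic asymmetric hydroxychlorination of a (Z)-enone with α-O/β-Cl regiochemistry in which one ytterbium centre works twice – as the chiral Yb binaphthoxide it delivers t-BuOO− to Cβ of the Yb-bound s-cis enone and the Yb enolate closes onto O–O faster than Cα–Cβ rotation (new Cα–O bond, cis-(2R,3R)-oxirane 25, while the nucleophilic peroxide ignores both furans and the trisubstituted alkene), then pyridinium chloride converts it into a YbCl3-type Lewis acid that chelates C=O and the oxirane O in a five-membered ring so that chloride attacks Cβ from the back (Cα is deactivated by the acyl group) with inversion to give the syn (2S,3S) chlorohydrin; the closest known reaction types are the lanthanide–BINOL Weitz–Scheffer epoxidation of cis-enones and the chelation-controlled C3 opening of glycidic esters by magnesium halides.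

**Compound list**
1 | pent-3-yn-1-ol | CC#CCCO | starting material
2 | 5-bromopent-2-yne | CC#CCCBr | intermediate
3 | prop-2-yn-1-ol | C#CCO | starting material
4 | pent-3-yn-1-ylmagnesium bromide | CC#CCC[Mg]Br | intermediate
5 | bromomagnesium (2Z)-3-(bromomagnesio)-2-(pent-3-yn-1-yl)prop-2-en-1-olate | Br[Mg]OC/C(CCC#CC)=C\[Mg]Br | intermediate
6 | (Z)-2-(iodomethylidene)hept-5-yn-1-ol | OC/C(CCC#CC)=C\I | intermediate
7 | furan-3-carbaldehyde | O=Cc1ccoc1 | starting material
8 | 3-ethynylfuran | C#Cc1ccoc1 | intermediate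
9 | (Z)-2-[3-(furan-3-yl)prop-2-yn-1-ylidene]hept-5-yn-1-ol | OC/C(CCC#CC)=C\C#Cc1ccoc1 | intermediate
10 | 2-(furan-3-ylmethyl)-4-(pent-3-yn-1-yl)furan | CC#CCCc1coc(Cc2ccoc2)c1 | intermediate
11 | chlorobis(cyclopentadienyl)[(2E)-5-[5-(furan-3-ylmethyl)furan-3-yl]pent-2-en-2-yl]zirconium (Cp drawn η1) | C/C(=C\CCc1coc(Cc2ccoc2)c1)[Zr](Cl)(C1C=CC=C1)C1C=CC=C1 | intermediate
12 | 2-(furan-3-ylmethyl)-4-[(3E)-4-iodopent-3-en-1-yl]furan | C/C(I)=C\CCc1coc(Cc2ccoc2)c1 | intermediate
13 | (3R)-3,7-dimethyloct-6-enoic acid | CC(C)=CCC[C@@H](C)CC(=O)O | starting material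
14 | 1-[(3R)-3,7-dimethyloct-6-enoyl]imidazole | CC(C)=CCC[C@@H](C)CC(=O)n1ccnc1 | intermediate
15 | (3R)-N-methoxy-N,3,7-trimethyloct-6-enamide | CC(C)=CCC[C@@H](C)CC(=O)N(C)OC | intermediate
16 | (3R)-N-methoxy-N,3-dimethyl-6-oxohexanamide | O=CCC[C@@H](C)CC(=O)N(C)OC | intermediate
17 | (3R)-6-hydroxy-N-methoxy-N,3-dimethylhexanamide | OCCC[C@@H](C)CC(=O)N(C)OC | intermediate
18 | (3R)-6-iodo-N-methoxy-N,3-dimethylhexanamide | ICCC[C@@H](C)CC(=O)N(C)OC | intermediate
19 | [(4R)-6-[methoxy(methyl)amino]-4-methyl-6-oxohexyl]zinc iodide | I[Zn]CCC[C@@H](C)CC(=O)N(C)OC | intermediate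
20 | (3R,7E)-10-[5-(furan-3-ylmethyl)furan-3-yl]-N-methoxy-N,3,7-trimethyldec-7-enamide | C/C(=C\CCc1coc(Cc2ccoc2)c1)CCC[C@@H](C)CC(=O)N(C)OC | intermediate
21 | (Z)-1-bromoprop-1-ene | C/C=C\Br | starting material
22 | (Z)-prop-1-en-1-yllithium | C/C=C\[Li] | intermediate
23 | lithium hemiaminal alkoxide from 20 plus 22 | C/C(=C\CCc1coc(Cc2ccoc2)c1)CCC[C@@H](C)CC([O-])(/C=C\C)N(C)OC.[Li+] | intermediate
24 | (2Z,6R,10E)-13-[5-(furan-3-ylmethyl)furan-3-yl]-6,10-dimethyltrideca-2,10-dien-4-one | C/C(=C\CCc1coc(Cc2ccoc2)c1)CCC[C@@H](C)CC(=O)/C=C\C | intermediate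
25 | (3R,7E)-10-[5-(furan-3-ylmethyl)furan-3-yl]-3,7-dimethyl-1-[(2R,3R)-3-methyloxiran-2-yl]dec-7-en-1-one | C/C(=C\CCc1coc(Cc2ccoc2)c1)CCC[C@@H](C)CC(=O)[C@@H]1O[C@@H]1C | intermediate
26 | (2S,3S,6R,10E)-2-chloro-13-[5-(furan-3-ylmethyl)furan-3-yl]-3-hydroxy-6,10-dimethyltridec-10-en-4-one | C/C(=C\CCc1coc(Cc2ccoc2)c1)CCC[C@@H](C)CC(=O)[C@H](O)[C@H](C)Cl | target

**Step count**
- Total: 11 steps (difuran branch, steps 1–5; citronellic acid branch, steps 6–8; union and endgame, steps 9–11).
- Longest linear sequence: 7 steps (1, 2, 4, 5, 9, 10, 11).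

**Three steps most likely to fail**

**Step 11 (the proposed new method).**
- Risks: reversible peroxide addition may isomerise Z to E, which would lead to the trans oxirane and then the anti chlorohydrin. Chloride may attack Cα instead of Cβ. The Lewis acid may trigger rearrangement of 25.
- The fallback sets out from 20 and comes back at 26. It reaches the syn product by double inversion on the E series, using known reactions only.
- (E)-Prop-1-enyllithium adds to 20 to give (2E,6R,10E)-13-[5-(furan-3-ylmethyl)furan-3-yl]-6,10-dimethyltrideca-2,10-dien-4-one F1.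
- La(Oi-Pr)3/(S)-BINOL/Ph3As=O with cumene hydroperoxide then gives the trans epoxide (3R,7E)-10-[5-(furan-3-ylmethyl)furan-3-yl]-3,7-dimethyl-1-[(2R,3S)-3-methyloxiran-2-yl]dec-7-en-1-one F2.
- MgBr2·OEt2 in Et2O at −20 °C opens F2 at Cβ with inversion to (2R,3S,6R,10E)-2-bromo-13-[5-(furan-3-ylmethyl)furan-3-yl]-3-hydroxy-6,10-dimethyltridec-10-en-4-one F3.
- LiCl in DMF (Finkelstein-type SN2) displaces bromide with a second inversion to give 26.

**Step 10.**
- Risks: partial loss of Z geometry in the vinyllithium or in the enone, and conjugate addition of the released amine.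
- The fallback sets out from 20 and comes back at 24. The geometry comes from a syn hydrogenation instead of a vinyl-metal.
- Prop-1-ynylmagnesium bromide adds to 20 to give (6R,10E)-13-[5-(furan-3-ylmethyl)furan-3-yl]-6,10-dimethyltridec-10-en-2-yn-4-one F4.
- Lindlar semihydrogenation (Pd/CaCO3–Pb, quinoline, H2, 1 atm, stopped at 1 equiv) gives 24.

**Step 2.**
- Risks: a moderate yield of the carbomagnesiation with a homopropargylic Grignard reagent, and protonated or doubly added by-products.
- The fallback sets out from 3 (with 8 and 2) and comes back at 9. It builds the Z-enynol by two site-selective cross-couplings on a diiodoalkene template.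
- Iodine adds anti to 3 to give (E)-2,3-diiodoprop-2-en-1-ol F5.
- Sonogashira coupling with 8 takes place at the less hindered terminal C–I and gives (E)-5-(furan-3-yl)-2-iodopent-2-en-4-yn-1-ol F6, in which the alkyne already sits cis to CH2OH.
- Zinc insertion into 2 gives pent-3-yn-1-ylzinc bromide F7.
- Negishi coupling of F7 (in excess, PdCl2(dppf)) with F6 replaces the remaining iodide with retention and delivers 9, which is cyclised to 10 as in step 4.

**Further compounds**
F1 | step 11 | (2E,6R,10E)-13-[5-(furan-3-ylmethyl)furan-3-yl]-6,10-dimethyltrideca-2,10-dien-4-one | C/C(=C\CCc1coc(Cc2ccoc2)c1)CCC[C@@H](C)CC(=O)/C=C/C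
F2 | step 11 | (3R,7E)-10-[5-(furan-3-ylmethyl)furan-3-yl]-3,7-dimethyl-1-[(2R,3S)-3-methyloxiran-2-yl]dec-7-en-1-one | C/C(=C\CCc1coc(Cc2ccoc2)c1)CCC[C@@H](C)CC(=O)[C@@H]1O[C@H]1C
F3 | step 11 | (2R,3S,6R,10E)-2-bromo-13-[5-(furan-3-ylmethyl)furan-3-yl]-3-hydroxy-6,10-dimethyltridec-10-en-4-one | C/C(=C\CCc1coc(Cc2ccoc2)c1)CCC[C@@H](C)CC(=O)[C@H](O)[C@@H](C)Br
F4 | step 10 | (6R,10E)-13-[5-(furan-3-ylmethyl)furan-3-yl]-6,10-dimethyltridec-10-en-2-yn-4-one | C/C(=C\CCc1coc(Cc2ccoc2)c1)CCC[C@@H](C)CC(=O)C#CC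
F5 | step 2 | (E)-2,3-diiodoprop-2-en-1-ol | OC/C(I)=C\I
F6 | step 2 | (E)-5-(furan-3-yl)-2-iodopent-2-en-4-yn-1-ol | OC/C(I)=C\C#Cc1ccoc1
F7 | step 2 | pent-3-yn-1-ylzinc bromide | CC#CCC[Zn]Br
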